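**Retrosynthetic overview**
1. The Z-coumarate is built on O18 of diol 34 (phosphonoacetate ester, then Z-selective olefination); the diene side chain comes from C12 tosylate 30 and buta-1,3-dien-2-ylmagnesium chloride (C12–C13 bond).
2. C8 and C9 come from dienone 26: methyl adds to C8=O while C9 is trigonal, then the new C8 hydroxyl directs hydrogenation of C9=C11; 26 comes from the 6-en-8-one 21 by α′-aldol condensation at C9.
3. The strategy rests on this feature: rings A and B share the C5–C10 bond, and C4 and C10 (both quaternary) together with C5 carry a methyl/methyl-syn, trans-fused pattern that one cycloaddition transition state can set.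
4. Octalin aldehyde 13 is therefore opened to trienal 12 (bonds C3–C4 and C5–C10); rings A and B are formed together in that one step, and no other ring is made.
5. Trienal 12 comes from (S)-1,2-epoxyhex-5-ene: acetylide opening, carboalumination–iodination, alkene cleavage, Wittig enal formation, Stille vinylation.

Key step: step 7

Remark: labdane numbering is used throughout, "syn" and "anti" mean the same or the opposite face as the C10 methyl group, and (S)-1,2-epoxyhex-5-ene and bis(2,2,2-trifluoroethyl)phosphonoacetic acid are taken as catalogue compounds.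

**Route**

Step 1
Reactants: 1 (S)-1,2-epoxyhex-5-ene; 2 lithium acetylide–ethylenediamine complex
Product: 3 (S)-oct-7-en-1-yn-4-ol
Conditions: LiC≡CH·H2NCH2CH2NH2, DMSO, 0 °C → rt; H2O
Reagents that add atoms: none
Why: SN2 opening of the terminal epoxide by the acetylide at the unsubstituted carbon leaves the stereocentre (later C8) untouched, so the S configuration is carried over.

Step 2
Reactants: 3 (S)-oct-7-en-1-yn-4-ol
Product: 4 (S)-tert-butyldimethyl(oct-7-en-1-yn-4-yloxy)silane
Conditions: TBSCl, imidazole, DMF, rt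
Reagents that add atoms: tert-butyldimethylsilyl chloride, CC(C)(C)[Si](C)(C)Cl
Why: Standard silylation of a secondary alcohol gives a bulky, weakly basic ether that tolerates the aluminium reagents and later sits equatorial in the cycloaddition tether.

Step 3
Reactants: 4 (S)-tert-butyldimethyl(oct-7-en-1-yn-4-yloxy)silane
Product: 6 (S,E)-tert-butyl[(1-iodo-2-methylocta-1,7-dien-4-yl)oxy]dimethylsilane, via alkenyldimethylalane 5 (not isolated)
Conditions: Me3Al, Cp2ZrCl2 (0.25 equiv), CH2Cl2, 0 °C → rt; then I2, THF, −30 → 0 °C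
Reagents that add atoms: trimethylaluminium, C[Al](C)C; iodine, II
Why: Negishi zirconium-catalysed carboalumination adds methyl and aluminium syn across the terminal alkyne with methyl on the internal carbon, and iodinolysis with retention gives the E iodoalkene; the isolated terminal alkene reacts far more slowly.

Step 4
Reactants: 6 (S,E)-tert-butyl[(1-iodo-2-methylocta-1,7-dien-4-yl)oxy]dimethylsilane
Product: 8 (4S,6E)-4-(tert-butyldimethylsilyloxy)-7-iodo-6-methylhept-6-enal, via vicinal diol 7 (not isolated)
Conditions: OsO4 (2 mol %), NaIO4 (4 equiv), 2,6-lutidine, dioxane/H2O (3:1), rt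
Reagents that add atoms: osmium tetroxide, O=[Os](=O)(=O)=O; sodium periodate, [Na+].[O-]I(=O)(=O)=O
Why: Lemieux–Johnson cleavage should take the monosubstituted terminal alkene in preference to the trisubstituted iodoalkene, which is deactivated by the halogen and more hindered.

Step 5
Reactants: 8 (4S,6E)-4-(tert-butyldimethylsilyloxy)-7-iodo-6-methylhept-6-enal; 9 2-(triphenylphosphoranylidene)propanal
Product: 10 (2E,6S,8E)-6-(tert-butyldimethylsilyloxy)-9-iodo-2,8-dimethylnona-2,8-dienal
Conditions: toluene, 90 °C
Reagents that add atoms: none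
Why: Wittig olefination with a stabilised ylide gives the E-2-methyl enal (formyl group cis to the vinylic hydrogen), the geometry the cycloaddition needs.

Step 6
Reactants: 10 (2E,6S,8E)-6-(tert-butyldimethylsilyloxy)-9-iodo-2,8-dimethylnona-2,8-dienal; 11 tributyl(vinyl)stannane
Product: 12 (2E,6S,8E)-6-(tert-butyldimethylsilyloxy)-2,8-dimethylundeca-2,8,10-trienal
Conditions: PdCl2(MeCN)2 (5 mol %), DMF, rt, dark
Reagents that add atoms: none
Why: Stille coupling proceeds with retention of the iodoalkene geometry under neutral conditions that the enal and silyl ether tolerate, giving the diene with its methyl inside and the tether outside.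

Step 7
Reactants: 12 (2E,6S,8E)-6-(tert-butyldimethylsilyloxy)-2,8-dimethylundeca-2,8,10-trienal
Product: 13 octalin aldehyde (trans-fused; C4 CH3 syn, CHO anti, H5 anti, C8 OTBS anti and equatorial)
Conditions: Me2AlCl (1.2 equiv), CH2Cl2, −78 → −20 °C; H2O
Reagents that add atoms: none
Why: Me2AlCl binds the formyl oxygen and lowers the enal LUMO, so that a concerted, asynchronous [4+2] cycloaddition of the C4=C5 enal to the C10=C1–C2=C3 diene can run at low temperature; the closest known reaction type is the Lewis acid-promoted intramolecular Diels–Alder reaction of (E)-2-methyl-2,8,10-undecatrienals to trans-fused octalin aldehydes. Ring A is closed as the new cyclohexene by both σ-bonds (C3–C4 and C5–C10), and ring B is closed by the C5–C10 bond across the four-carbon tether C6–C9, which adopts a chair. C4 and C5 are fixed relative to each other by suprafacial addition to the E enal (CHO cis to H5), and C10 relative to C5 by the endo position of the aluminium-bound formyl group, which gives the trans fusion and puts the C4 and C10 methyls syn. The absolute sense comes from the S silyloxy carbon C8, whose OTBS group stays equatorial on the chair tether because the other diene face would force it axial and syn to the C10 methyl. The step needs endo over exo selectivity and diene-face selectivity, which the Lewis acid (formyl endo, α-methyl exo) and the C8 substituent should secure, and it needs the cycloaddition at the fully substituted C10 terminus to outrun cationic degradation of the diene, for which a proton-scavenging alkylaluminium chloride and low temperature are chosen.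

Step 8
Reactants: 13 octalin aldehyde
Product: 14 C18 primary alcohol
Conditions: NaBH4, MeOH, 0 °C
Reagents that add atoms: none
Why: Borohydride reduction of the neopentyl aldehyde creates no stereocentre and turns C18 into a group that can be masked before the enolate chemistry.

Step 9
Reactants: 14 C18 primary alcohol
Product: 15 C18 tert-butyldiphenylsilyl ether
Conditions: TBDPSCl, imidazole, DMAP (cat.), DMF, 40 °C
Reagents that add atoms: tert-butyldiphenylsilyl chloride, CC(C)(C)[Si](Cl)(c1ccccc1)c1ccccc1
Why: Silylation with a group that survives the acid cleavage of the C8 TBS ether and all later base and organometallic steps, and that fluoride removes at the end without touching the diene.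

Step 10
Reactants: 15 C18 tert-butyldiphenylsilyl ether
Product: 16 saturated trans-decalin bis-silyl ether
Conditions: H2 (1 atm), 10% Pd/C, EtOAc, rt
Reagents that add atoms: none
Why: Heterogeneous hydrogenation of the cis-disubstituted C1=C2 bond creates no stereocentre and clears ring A of unsaturation before ring B is worked on.

Step 11
Reactants: 16 saturated trans-decalin bis-silyl ether
Product: 17 C8 alcohol
Conditions: CSA (0.1 equiv), MeOH/CH2Cl2 (1:1), 0 °C → rt
Reagents that add atoms: none
Why: Acid-catalysed methanolysis cleaves the secondary TBS ether much faster than the neopentyl TBDPS ether (orthogonal silyl ether deprotection).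

Step 12
Reactants: 17 C8 alcohol
Product: 18 8-ketone
Conditions: Dess–Martin periodinane, CH2Cl2, rt
Reagents that add atoms: none
Why: Dess–Martin oxidation of the secondary alcohol under neutral conditions; the C8 stereocentre has done its work and is erased.

Step 13
Reactants: 18 8-ketone
Product: 21 6-en-8-one, via lithium enolate 19 (not isolated), via silyl enol ether 20 (not isolated)
Conditions: LiN(iPr)2, THF, −78 °C; TMSCl; then Pd(OAc)2 (1.05 equiv), MeCN, rt
Reagents that add atoms: none
Why: Saegusa–Ito oxidation: kinetic deprotonation goes to C7 (C9 is neopentyl), and dehydrosilylation can only give C6=C7 because C10 is quaternary; the new alkene blocks C7 so that C9 becomes the only enolisable position.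

Step 14
Reactants: 21 6-en-8-one; 22 (tert-butyldimethylsilyloxy)acetaldehyde
Product: 24 aldol adduct at C9 (mixture at C9 and C11), via lithium dienolate 23 (not isolated)
Conditions: LiN(iPr)2, THF, −78 °C; then 22; AcOH quench at −78 °C
Reagents that add atoms: none
Why: Kinetic α′-deprotonation of the enone gives the cross-conjugated dienolate, whose aldol addition attaches C11 and C12 to C9; the two new stereocentres are removed in the next step.

Step 15
Reactants: 24 aldol adduct at C9
Product: 26 9(11)-alkylidene dienone, via mesylate 25 (not isolated)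
Conditions: MsCl, Et3N, CH2Cl2, 0 °C; then DBU, rt
Reagents that add atoms: none
Why: Mesylation and E1cB elimination give the α-alkylidene ketone, which makes C9 trigonal so that no axial C9 substituent flanks the C8 carbonyl; the C9=C11 geometry is of no consequence.

Step 16
Reactants: 26 9(11)-alkylidene dienone
Product: 27 tertiary bis-allylic alcohol (C8 OH syn, C8 CH3 anti)
Conditions: MeLi, CeCl3, THF, −78 °C; H2O
Reagents that add atoms: methyllithium, [Li]C
Why: Organocerium 1,2-addition to the cross-conjugated dienone: the pseudoaxial C10 methyl is the only group over the flat C6–C9 array, so methyl should add from the opposite face and set C8 with CH3 anti and OH syn.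

Step 17
Reactants: 27 tertiary bis-allylic alcohol
Product: 28 saturated carbinol (C9 CH2CH2OTBS anti and axial, H9 syn)
Conditions: H2 (1 atm), [Ir(cod)(PCy3)(py)]PF6 (10 mol %), CH2Cl2, 0 °C → rt
Reagents that add atoms: none
Why: Hydroxyl-directed homogeneous hydrogenation: iridium bound to the C8 hydroxyl delivers H2 to the same face of C9=C11, so H9 ends syn and the C11 chain anti (the kinetically set, axial C9 epimer), and C6=C7 is reduced in the same operation.

Step 18
Reactants: 28 saturated carbinol
Product: 29 8,12-diol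
Conditions: PPTS (0.2 equiv), MeOH, rt
Reagents that add atoms: none
Why: Mild acid methanolysis removes the primary TBS ether and leaves the TBDPS ether and the tertiary alcohol alone.

Step 19
Reactants: 29 8,12-diol
Product: 30 C12 tosylate
Conditions: TsCl, pyridine, DMAP (cat.), CH2Cl2, 0 °C
Reagents that add atoms: 4-toluenesulfonyl chloride, Cc1ccc(cc1)S(Cl)(=O)=O
Why: Selective sulfonylation of the primary hydroxyl; the tertiary C8 hydroxyl does not react, and its trans-diaxial relation to the C9 chain rules out ring closure to a cyclic ether.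

Step 20
Reactants: 31 chloroprene
Product: 32 buta-1,3-dien-2-ylmagnesium chloride (THF solution, used directly)
Conditions: Mg, ZnCl2 (cat.), BrCH2CH2Br (cat.), THF, reflux
Reagents that add atoms: magnesium, [Mg]
Why: Grignard formation from the vinylic chloride with activated magnesium gives the known 2-butadienyl reagent.

Step 21
Reactants: 30 C12 tosylate; 32 buta-1,3-dien-2-ylmagnesium chloride
Product: 33 diene (C18 OTBDPS, C8 OH free)
Conditions: 32 (4 equiv), Li2CuCl4 (5 mol %), THF, −20 °C → rt; H2O
Reagents that add atoms: none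
Why: Copper-catalysed cross-coupling of a primary tosylate with the dienyl Grignard reagent forms the C12–C13 bond and gives the 2-alkylbuta-1,3-diene; the first equivalent only deprotonates the C8 hydroxyl.

Step 22
Reactants: 33 diene
Product: 34 8,18-diol
Conditions: Bu4NF, THF, rt → 40 °C; H2O
Reagents that add atoms: none
Why: Fluoride desilylation frees the neopentyl C18 hydroxyl under conditions that do not affect the diene or the tertiary alcohol.

Step 23
Reactants: 34 8,18-diol; 35 bis(2,2,2-trifluoroethyl)phosphonoacetic acid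
Product: 36 C18 phosphonoacetate
Conditions: DCC, DMAP (cat.), CH2Cl2, 0 °C → rt
Reagents that add atoms: none
Why: Steglich esterification acylates the primary hydroxyl only, since the tertiary C8 hydroxyl is too hindered.

Step 24
Reactants: 36 C18 phosphonoacetate; 37 4-(tert-butyldimethylsilyloxy)benzaldehyde
Product: 39 (Z)-4-(tert-butyldimethylsilyloxy)cinnamate, via potassium phosphonate carbanion 38 (not isolated)
Conditions: KN(SiMe3)2, 18-crown-6, THF, −78 °C; then 37
Reagents that add atoms: none
Why: Still–Gennari variant of the Horner–Wadsworth–Emmons reaction: the electron-poor phosphonate and the dissociated potassium counter-ion make elimination from the first-formed adduct fast, which should give the Z alkene.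

Step 25
Reactants: 39 (Z)-4-(tert-butyldimethylsilyloxy)cinnamate
Product: 40 target CNP0197278.4
Conditions: Bu4NF, AcOH (1:1), THF, 0 °C, dark
Reagents that add atoms: none
Why: Buffered fluoride cleavage of the aryl silyl ether; the buffer and exclusion of light are meant to prevent Z to E isomerisation through the free phenoxide.

**Compound list**
1 | (S)-1,2-epoxyhex-5-ene | C=CCC[C@H]1CO1 | starting material
2 | lithium acetylide–ethylenediamine complex | [Li]C#C.NCCN | starting material
3 | (S)-oct-7-en-1-yn-4-ol | C#CC[C@@H](O)CCC=C | intermediate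
4 | (S)-tert-butyldimethyl(oct-7-en-1-yn-4-yloxy)silane | C#CC[C@@H](O[Si](C)(C)C(C)(C)C)CCC=C | intermediate
5 | dimethyl[(1E,4S)-4-(tert-butyldimethylsilyloxy)-2-methylocta-1,7-dien-1-yl]aluminium | C[Al](C)/C=C(\C)C[C@@H](O[Si](C)(C)C(C)(C)C)CCC=C | intermediate
6 | (S,E)-tert-butyl[(1-iodo-2-methylocta-1,7-dien-4-yl)oxy]dimethylsilane | I/C=C(\C)C[C@@H](O[Si](C)(C)C(C)(C)C)CCC=C | intermediate
7 | (5S,7E)-5-(tert-butyldimethylsilyloxy)-8-iodo-7-methyloct-7-ene-1,2-diol (both C2 epimers) | I/C=C(\C)C[C@@H](O[Si](C)(C)C(C)(C)C)CCC(O)CO | intermediate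
8 | (4S,6E)-4-(tert-butyldimethylsilyloxy)-7-iodo-6-methylhept-6-enal | I/C=C(\C)C[C@@H](O[Si](C)(C)C(C)(C)C)CCC=O | intermediate
9 | 2-(triphenylphosphoranylidene)propanal | CC(C=O)=P(c1ccccc1)(c1ccccc1)c1ccccc1 | starting material
10 | (2E,6S,8E)-6-(tert-butyldimethylsilyloxy)-9-iodo-2,8-dimethylnona-2,8-dienal | I/C=C(\C)C[C@@H](O[Si](C)(C)C(C)(C)C)CC/C=C(\C)C=O | intermediate
11 | tributyl(vinyl)stannane | C=C[Sn](CCCC)(CCCC)CCCC | starting material
12 | (2E,6S,8E)-6-(tert-butyldimethylsilyloxy)-2,8-dimethylundeca-2,8,10-trienal | C=C/C=C(\C)C[C@@H](O[Si](C)(C)C(C)(C)C)CC/C=C(\C)C=O | intermediate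
13 | octalin aldehyde: 8-(tert-butyldimethylsilyloxy)-4,10-dimethyl-1,2-didehydro-trans-decalin-4-carbaldehyde (C4 CH3 syn, CHO anti, H5 anti, C8 OTBS anti and equatorial) | C1[C@]2(C)C=CC[C@](C)(C=O)[C@H]2CC[C@@H]1O[Si](C)(C)C(C)(C)C | intermediate
14 | C18 primary alcohol of 13 (CH2OH on C4 anti) | C1[C@]2(C)C=CC[C@](C)(CO)[C@H]2CC[C@@H]1O[Si](C)(C)C(C)(C)C | intermediate
15 | C18 tert-butyldiphenylsilyl ether of 14 | C1[C@]2(C)C=CC[C@](C)(CO[Si](c3ccccc3)(c3ccccc3)C(C)(C)C)[C@H]2CC[C@@H]1O[Si](C)(C)C(C)(C)C | intermediate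
16 | saturated trans-decalin bis-silyl ether (C8 OTBS anti, C18 OTBDPS) | C1[C@]2(C)CCC[C@](C)(CO[Si](c3ccccc3)(c3ccccc3)C(C)(C)C)[C@H]2CC[C@@H]1O[Si](C)(C)C(C)(C)C | intermediate
17 | C8 alcohol (OH anti, equatorial; C18 OTBDPS) | C1[C@]2(C)CCC[C@](C)(CO[Si](c3ccccc3)(c3ccccc3)C(C)(C)C)[C@H]2CC[C@@H]1O | intermediate
18 | 8-ketone (C18 OTBDPS) | O=C1C[C@]2(C)CCC[C@](C)(CO[Si](c3ccccc3)(c3ccccc3)C(C)(C)C)[C@H]2CC1 | intermediate
19 | lithium 7-en-8-olate of 18 | [Li]OC1C[C@]2(C)CCC[C@](C)(CO[Si](c3ccccc3)(c3ccccc3)C(C)(C)C)[C@H]2CC=1 | intermediate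
20 | 8-(trimethylsilyloxy)-7-ene of 18 | C[Si](C)(C)OC1C[C@]2(C)CCC[C@](C)(CO[Si](c3ccccc3)(c3ccccc3)C(C)(C)C)[C@H]2CC=1 | intermediate
21 | 6-en-8-one (C18 OTBDPS) | O=C1C[C@]2(C)CCC[C@](C)(CO[Si](c3ccccc3)(c3ccccc3)C(C)(C)C)[C@H]2C=C1 | intermediate
22 | (tert-butyldimethylsilyloxy)acetaldehyde | O=CCO[Si](C)(C)C(C)(C)C | starting material
23 | lithium 6,8(9)-dien-8-olate of 21 | [Li]OC1=C[C@]2(C)CCC[C@](C)(CO[Si](c3ccccc3)(c3ccccc3)C(C)(C)C)[C@H]2C=C1 | intermediate
24 | 9-[2-(tert-butyldimethylsilyloxy)-1-hydroxyethyl]-6-en-8-one (mixture at C9 and C11) | O=C1C(C(O)CO[Si](C)(C)C(C)(C)C)[C@]2(C)CCC[C@](C)(CO[Si](c3ccccc3)(c3ccccc3)C(C)(C)C)[C@H]2C=C1 | intermediate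
25 | C11 methanesulfonate of 24 | O=C1C(C(OS(C)(=O)=O)CO[Si](C)(C)C(C)(C)C)[C@]2(C)CCC[C@](C)(CO[Si](c3ccccc3)(c3ccccc3)C(C)(C)C)[C@H]2C=C1 | intermediate
26 | 12-(tert-butyldimethylsilyloxy)-6,9(11)-dien-8-one (C9=C11 geometry not defined) | O=C1C(=CCO[Si](C)(C)C(C)(C)C)[C@]2(C)CCC[C@](C)(CO[Si](c3ccccc3)(c3ccccc3)C(C)(C)C)[C@H]2C=C1 | intermediate
27 | 8-hydroxy-8-methyl-6,9(11)-diene (C8 OH syn, CH3 anti; C12 OTBS, C18 OTBDPS) | CC(C)(C)[Si](C)(C)OCC=C1[C@]2(C)CCC[C@](C)(CO[Si](c3ccccc3)(c3ccccc3)C(C)(C)C)[C@H]2C=C[C@@]1(C)O | intermediate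
28 | saturated carbinol (C9 CH2CH2OTBS anti and axial, H9 syn; C8 OH syn, CH3 anti; C18 OTBDPS) | CC(C)(C)[Si](C)(C)OCC[C@@H]1[C@]2(C)CCC[C@](C)(CO[Si](c3ccccc3)(c3ccccc3)C(C)(C)C)[C@H]2CC[C@@]1(C)O | intermediate
29 | 8,12-diol (C18 OTBDPS) | OCC[C@@H]1[C@]2(C)CCC[C@](C)(CO[Si](c3ccccc3)(c3ccccc3)C(C)(C)C)[C@H]2CC[C@@]1(C)O | intermediate
30 | C12 4-toluenesulfonate of 29 | Cc4ccc(cc4)S(=O)(=O)OCC[C@@H]1[C@]2(C)CCC[C@](C)(CO[Si](c3ccccc3)(c3ccccc3)C(C)(C)C)[C@H]2CC[C@@]1(C)O | intermediate
31 | chloroprene (2-chlorobuta-1,3-diene) | C=CC(Cl)=C | starting material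
32 | buta-1,3-dien-2-ylmagnesium chloride | C=CC(=C)[Mg]Cl | intermediate
33 | 18-(tert-butyldiphenylsilyloxy)labda-13(16),14-dien-8-ol stereoisomer (C8 OH syn, C9 chain anti) | C=CC(=C)CC[C@@H]1[C@]2(C)CCC[C@](C)(CO[Si](c3ccccc3)(c3ccccc3)C(C)(C)C)[C@H]2CC[C@@]1(C)O | intermediate
34 | labda-13(16),14-diene-8,18-diol stereoisomer | C=CC(=C)CC[C@@H]1[C@]2(C)CCC[C@](C)(CO)[C@H]2CC[C@@]1(C)O | intermediate
35 | bis(2,2,2-trifluoroethyl)phosphonoacetic acid | OC(=O)CP(=O)(OCC(F)(F)F)OCC(F)(F)F | starting material
36 | 18-O-{[bis(2,2,2-trifluoroethoxy)phosphoryl]acetyl} derivative of 34 | C=CC(=C)CC[C@@H]1[C@]2(C)CCC[C@](C)(COC(=O)CP(=O)(OCC(F)(F)F)OCC(F)(F)F)[C@H]2CC[C@@]1(C)O | intermediate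
37 | 4-(tert-butyldimethylsilyloxy)benzaldehyde | O=Cc1ccc(O[Si](C)(C)C(C)(C)C)cc1 | starting material
38 | potassium carbanion of 36 | C=CC(=C)CC[C@@H]1[C@]2(C)CCC[C@](C)(COC(=O)[CH-]P(=O)(OCC(F)(F)F)OCC(F)(F)F)[C@H]2CC[C@@]1(C)O.[K+] | intermediate
39 | 18-O-[(Z)-4-(tert-butyldimethylsilyloxy)cinnamoyl] derivative of 34 | C=CC(=C)CC[C@@H]1[C@]2(C)CCC[C@](C)(COC(=O)/C=C\c3ccc(O[Si](C)(C)C(C)(C)C)cc3)[C@H]2CC[C@@]1(C)O | intermediate
40 | CNP0197278.4: 8-hydroxylabda-13(16),14-dien-18-yl (Z)-4-hydroxycinnamate stereoisomer (C4 CH3 syn, CH2O anti; H5 anti; C8 OH syn, CH3 anti; C9 chain anti) | C=CC(=C)CC[C@@H]1[C@]2(C)CCC[C@](C)(COC(=O)/C=C\c3ccc(O)cc3)[C@H]2CC[C@@]1(C)O | target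

**Step count**
Total: 25 steps. Longest linear sequence: 24 steps (steps 1–19 and 21–25; step 20 prepares the Grignard reagent).

**Steps most likely to fail**

Step 7 (cycloaddition). The C5–C10 bond must form at a fully substituted diene terminus whose methyl points into the diene, and the endo mode builds a syn relation between the C4 and C10 methyls. The cycloaddition may therefore be slower than Lewis acid-induced oligomerisation of the diene, or the exo mode may compete. Fallback, from 12 back to 13: trienal 12 is heated with ethylene glycol and PPTS in benzene (water removal) to give the trienal 1,3-dioxolane F1. Catalytic TMSOTf in CH2Cl2 at −78 °C opens the acetal to an alkoxy-stabilised allyl cation, a much stronger dienophile, and the ionic Diels–Alder reaction should give the octalin dioxolane F2 through the same endo, chair-tether arrangement. Hydrolysis of F2 (PPTS, wet acetone) returns aldehyde 13.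

Step 17 (directed hydrogenation). Hydrogen delivery to C9 from the hydroxyl face requires the iridium centre to sit next to the axial C10 methyl. If that coordination is too hindered, hydrogen may add from the open face, reduction may stop at C9=C11, or the bis-allylic alcohol may ionise. Fallback, from 21 back to 29, which sets C9 first by enolate alkylation: enone 21 is deprotonated at C9 (LiN(iPr)2, THF, −78 °C) and allylated with allyl bromide (DMPU) anti to the C10 methyl to give the 9-allyl enone F3. Conjugate reduction with [(Ph3P)CuH]6 in wet THF gives the saturated 9-allyl ketone F4 without touching the allyl group or C9. Dimethylsulfoxonium methylide (Me3S(O)I, NaH, DMSO) adds reversibly and should close the spiro-epoxide F5 with the new C–C bond equatorial and anti to the C10 methyl. LiAlH4 opens F5 at the methylene carbon to the 9-allyl tertiary alcohol F6, and ozonolysis of the allyl group with NaBH4 work-up returns diol 29.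

Step 21 (copper-catalysed coupling). The dienyl Grignard reagent may react through its allenic form, or the tosylate may be eliminated or reduced, while the free C8 hydroxyl consumes reagent. Fallback, from 30 back to 33: tosylate 30 is displaced with lithium acetylide–ethylenediamine complex 2 in DMSO to give the terminal alkyne F7. Enyne cross-metathesis of F7 with ethylene (1 atm) and second-generation Grubbs catalyst, RuCl2(=CHPh)(H2IMes)(PCy3), in CH2Cl2 then gives the 2-substituted buta-1,3-diene 33.

**Further compounds**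
F1 | step 7 | 1,3-dioxolane of trienal 12 | C=C/C=C(\C)C[C@@H](O[Si](C)(C)C(C)(C)C)CC/C=C(\C)C1OCCO1
F2 | step 7 | 1,3-dioxolane of octalin aldehyde 13 | C1[C@]2(C)C=CC[C@](C)(C3OCCO3)[C@H]2CC[C@@H]1O[Si](C)(C)C(C)(C)C
F3 | step 17 | 9-allyl-6-en-8-one (allyl anti to the C10 methyl; C18 OTBDPS) | C=CC[C@@H]1[C@]2(C)CCC[C@](C)(CO[Si](c3ccccc3)(c3ccccc3)C(C)(C)C)[C@H]2C=CC1=O
F4 | step 17 | 9-allyl-8-ketone (allyl anti, axial; C18 OTBDPS) | C=CC[C@@H]1[C@]2(C)CCC[C@](C)(CO[Si](c3ccccc3)(c3ccccc3)C(C)(C)C)[C@H]2CCC1=O
F5 | step 17 | 8,17-spiro-epoxide of F4 (oxygen syn and axial, CH2 anti and equatorial) | C=CC[C@@H]1[C@]2(C)CCC[C@](C)(CO[Si](c3ccccc3)(c3ccccc3)C(C)(C)C)[C@H]2CC[C@@]14OC4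
F6 | step 17 | 9-allyl-8-methyl-8-ol (C8 OH syn, CH3 anti; allyl anti; C18 OTBDPS) | C=CC[C@@H]1[C@]2(C)CCC[C@](C)(CO[Si](c3ccccc3)(c3ccccc3)C(C)(C)C)[C@H]2CC[C@@]1(C)O
F7 | step 21 | terminal alkyne: 9-(but-3-yn-1-yl)-8-methyl-8-ol (C18 OTBDPS) | C#CCC[C@@H]1[C@]2(C)CCC[C@](C)(CO[Si](c3ccccc3)(c3ccccc3)C(C)(C)C)[C@H]2CC[C@@]1(C)O
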